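**Plan**

- Ring C is cut at O1–C2 and at C3–OH (oxidative cyclisation of a 2'-hydroxychalcone), then the chalcone Cα=Cβ bond is cut (aldol condensation), giving a ring-A acetophenone and a ring-B benzaldehyde.
- Ring B is a 1,2,3,4-tetrasubstituted benzene: the carbon substituent on C1', the prenyl group on C2' and the oxygens on C3' and C4' are contiguous, and C5'/C6' carry hydrogen. It is cut at C2'–C3' and C1'–C6' into a prenylated ynoate (C1', C2') and 3-methoxyfuran (C3'–C6' with the C3' oxygen).
- Forward order: ring B is made first by cycloaddition/aromatisation and adjusted to the bis-MOM aldehyde; the ring-A ketone comes from 4-methylresorcinol; the two are joined by Claisen–Schmidt condensation; ring C closes last by Algar–Flynn–Oyamada oxidation; the MOM groups are then removed.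
- Stereochemistry: the target has no stereocentre. The transient stereocentres (oxabicycle, aldol adduct, dihydroflavonol) are erased, and the chalcone E geometry is thermodynamic.

Key step: step 3

Remark: the target contains no stereogenic centre and no stereogenic double bond (the prenyl alkene carries two identical methyl groups), so it is one achiral compound and no enantiocontrol is needed.

**Route**

Step 1
Reactants: 1 3-bromofuran
Product: 2 3-methoxyfuran
Conditions: NaOMe (3 equiv), CuBr (0.2 equiv), MeOH–DMF, 100 °C, sealed vessel; distillation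
Reagents that add atoms: sodium methoxide, [Na+].[O-]C
Why: Ullmann-type copper-catalysed C–O coupling of a heteroaryl bromide with methoxide is the standard entry to 3-methoxyfuran, which should be isolated by careful distillation because it is volatile and acid-sensitive.

Step 2
Reactants: 3 methyl propiolate; 4 prenyl bromide (1-bromo-3-methylbut-2-ene)
Product: 5 methyl 6-methylhept-5-en-2-ynoate
Conditions: CuI (0.1 equiv), K2CO3 (1.5 equiv), DMF, 0 °C → rt
Reagents that add atoms: none
Why: In this copper-catalysed alkyne–allyl halide coupling, the copper(I) acetylide formed from the acidic propiolate C–H attacks the unhindered primary carbon of prenyl bromide, and the weak heterogeneous base at low temperature should limit isomerisation of the skipped enynoate to the allenoate.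

Step 3
Reactants: 2 3-methoxyfuran; 5 methyl 6-methylhept-5-en-2-ynoate
Product: 7 methyl 3-hydroxy-4-methoxy-2-(3-methylbut-2-en-1-yl)benzoate, via 7-oxanorbornadiene cycloadduct 6 (not isolated)
Conditions: 2 (2 equiv), toluene (1 M), BHT (cat.), 90 °C, sealed tube; then PPTS (0.1 equiv), CH2Cl2, rt
Reagents that add atoms: none
Why: The 3-methoxy group raises the furan HOMO and puts its largest coefficient on C2, which bonds to the electrophilic β-carbon of the ynoate (the carbon bearing the prenyl methylene) while furan C5 bonds to the ester-bearing α-carbon in an asynchronous, thermally allowed [4π+2π] cycloaddition; this forms C2'–C3' and C1'–C6' and closes the six-membered carbocycle of ring B as oxanorbornadiene 6. The reaction type is the known Diels–Alder addition of 3-alkoxyfurans to acetylenic esters followed by acid-promoted oxanorbornadiene-to-phenol isomerisation. Under PPTS the bridging C–O bond ionises at C6', because that cation is a vinylogous oxocarbenium ion stabilised by the methoxy group on C4', so the oxygen stays on C3' next to the prenyl group and loss of the C3' proton aromatises the ring. The two bridgehead stereocentres of racemic 6 are destroyed on aromatisation, so no stereocentre has to be controlled. The step needs regioselectivity in both the cycloaddition and the bridge opening, and the 3-methoxy substituent secures both; the alkyne reacts in preference to the unactivated prenyl alkene because only the alkyne is conjugated with the ester, and the mild acid should leave the o-prenylphenol uncyclised.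

Step 4
Reactants: 7 methyl 3-hydroxy-4-methoxy-2-(3-methylbut-2-en-1-yl)benzoate
Product: 8 methyl 4-methoxy-3-(methoxymethoxy)-2-(3-methylbut-2-en-1-yl)benzoate
Conditions: NaH (1.2 equiv), MOMCl (1.3 equiv), THF–DMF, 0 °C → rt
Reagents that add atoms: chloromethyl methyl ether, COCCl
Why: Williamson-type O-alkylation of the sodium phenoxide converts the phenol into a neutral acetal, so that the later demethylation is not retarded by a phenoxide on the ring.

Step 5
Reactants: 8 methyl 4-methoxy-3-(methoxymethoxy)-2-(3-methylbut-2-en-1-yl)benzoate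
Product: 9 [4-methoxy-3-(methoxymethoxy)-2-(3-methylbut-2-en-1-yl)phenyl]methanol
Conditions: LiAlH4, THF, 0 °C; Fieser work-up
Reagents that add atoms: none
Why: Hydride reduction of the aryl ester should give the benzylic alcohol, since the acetal, the aryl ether and the isolated alkene are inert to LiAlH4.

Step 6
Reactants: 9 [4-methoxy-3-(methoxymethoxy)-2-(3-methylbut-2-en-1-yl)phenyl]methanol
Product: 10 4-methoxy-3-(methoxymethoxy)-2-(3-methylbut-2-en-1-yl)benzaldehyde
Conditions: activated MnO2 (excess), CH2Cl2, rt
Reagents that add atoms: none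
Why: Heterogeneous MnO2 oxidation is selective for benzylic alcohols, stops at the aldehyde and leaves the prenyl group alone.

Step 7
Reactants: 10 4-methoxy-3-(methoxymethoxy)-2-(3-methylbut-2-en-1-yl)benzaldehyde
Product: 11 4-hydroxy-3-(methoxymethoxy)-2-(3-methylbut-2-en-1-yl)benzaldehyde
Conditions: NaSEt (3 equiv), DMF, 90 °C; then 0.5 M HCl to pH 5, 0 °C
Reagents that add atoms: none
Why: In this SN2 O-demethylation by a soft thiolate, the methoxy group para to the formyl group should be cleaved selectively because its aryloxide leaving group is conjugated with the aldehyde, whereas the MOM-bearing oxygen is meta to it and the prenyl group is inert.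

Step 8
Reactants: 11 4-hydroxy-3-(methoxymethoxy)-2-(3-methylbut-2-en-1-yl)benzaldehyde
Product: 12 3,4-bis(methoxymethoxy)-2-(3-methylbut-2-en-1-yl)benzaldehyde
Conditions: MOMCl (1.5 equiv), K2CO3, acetone, rt
Reagents that add atoms: chloromethyl methyl ether, COCCl
Why: The acidic para-formyl phenol is O-alkylated under mild carbonate conditions (Williamson etherification), which removes the phenoxide that would deactivate the aldehyde in the aldol step.

Step 9
Reactants: 13 4-methylresorcinol (4-methylbenzene-1,3-diol)
Product: 14 1-(2,4-dihydroxy-5-methylphenyl)ethan-1-one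
Conditions: AcOH, ZnCl2 (fused), 140 °C
Reagents that add atoms: acetic acid, CC(=O)O
Why: Nencki (Friedel–Crafts) C-acylation of a resorcinol goes to C6, para to one hydroxyl and ortho to the other, because the site between the two hydroxyls is hindered; this places the methyl group at C5 of the acetophenone.

Step 10
Reactants: 14 1-(2,4-dihydroxy-5-methylphenyl)ethan-1-one
Product: 15 1-[2-hydroxy-4-(methoxymethoxy)-5-methylphenyl]ethan-1-one
Conditions: MOMCl (1.1 equiv), K2CO3, acetone, rt
Reagents that add atoms: chloromethyl methyl ether, COCCl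
Why: The 2-OH is held in a hydrogen bond to the ketone and is far less nucleophilic, so one equivalent of MOMCl should etherify only the 4-OH (regioselective Williamson etherification).

Step 11
Reactants: 12 3,4-bis(methoxymethoxy)-2-(3-methylbut-2-en-1-yl)benzaldehyde; 15 1-[2-hydroxy-4-(methoxymethoxy)-5-methylphenyl]ethan-1-one
Product: 17 (2E)-3-[3,4-bis(methoxymethoxy)-2-(3-methylbut-2-en-1-yl)phenyl]-1-[2-hydroxy-4-(methoxymethoxy)-5-methylphenyl]prop-2-en-1-one, via β-hydroxy ketone aldol adduct 16 (not isolated)
Conditions: KOH (50 % aq., excess), EtOH, rt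
Reagents that add atoms: none
Why: In this Claisen–Schmidt condensation the ketone enolate adds to the non-enolisable aldehyde and the aldol adduct dehydrates by E1cB to the conjugated enone, whose E geometry is the thermodynamic one.

Step 12
Reactants: 17 the 2'-hydroxychalcone
Product: 19 2-[3,4-bis(methoxymethoxy)-2-(3-methylbut-2-en-1-yl)phenyl]-3-hydroxy-7-(methoxymethoxy)-6-methyl-4H-chromen-4-one, via trans-3-hydroxyflavanone 18 (not isolated)
Conditions: 30 % H2O2, 2 M NaOH, MeOH–THF, 0 °C → rt
Reagents that add atoms: hydrogen peroxide, OO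
Why: In the Algar–Flynn–Oyamada reaction the 2'-phenoxide closes the pyranone by 6-endo oxa-Michael addition while hydroperoxide oxygenates Cα, and the resulting trans-dihydroflavonol is dehydrogenated in situ; the free 6'-position favours flavonol over aurone, and nucleophilic alkaline peroxide should not touch the electron-rich prenyl alkene.

Step 13
Reactants: 19 the tris-MOM flavonol
Product: 20 2-[3,4-dihydroxy-2-(3-methylbut-2-en-1-yl)phenyl]-3,7-dihydroxy-6-methyl-4H-chromen-4-one (CNP0154747.0)
Conditions: 3 M aq. HCl–MeOH (1:5), 45 °C, monitored and stopped at full conversion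
Reagents that add atoms: none
Why: Acid-catalysed methanolysis of the three aryl MOM acetals frees the phenols, and dilute acid at moderate temperature should keep cyclisation of the prenyl group onto the 3'-OH (chroman formation) slow.

**Compound list**

1 | 3-bromofuran | Brc1ccoc1 | starting material
2 | 3-methoxyfuran | COc1ccoc1 | intermediate
3 | methyl propiolate | C#CC(=O)OC | starting material
4 | prenyl bromide (1-bromo-3-methylbut-2-ene) | CC(C)=CCBr | starting material
5 | methyl 6-methylhept-5-en-2-ynoate | COC(=O)C#CCC=C(C)C | intermediate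
6 | methyl 5-methoxy-3-(3-methylbut-2-en-1-yl)-7-oxabicyclo[2.2.1]hepta-2,5-diene-2-carboxylate (racemic, not isolated) | COC(=O)C1=C(CC=C(C)C)C2OC1C=C2OC | intermediate
7 | methyl 3-hydroxy-4-methoxy-2-(3-methylbut-2-en-1-yl)benzoate | COC(=O)c1ccc(OC)c(O)c1CC=C(C)C | intermediate
8 | methyl 4-methoxy-3-(methoxymethoxy)-2-(3-methylbut-2-en-1-yl)benzoate | COCOc1c(OC)ccc(C(=O)OC)c1CC=C(C)C | intermediate
9 | [4-methoxy-3-(methoxymethoxy)-2-(3-methylbut-2-en-1-yl)phenyl]methanol | COCOc1c(OC)ccc(CO)c1CC=C(C)C | intermediate
10 | 4-methoxy-3-(methoxymethoxy)-2-(3-methylbut-2-en-1-yl)benzaldehyde | COCOc1c(OC)ccc(C=O)c1CC=C(C)C | intermediate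
11 | 4-hydroxy-3-(methoxymethoxy)-2-(3-methylbut-2-en-1-yl)benzaldehyde | COCOc1c(O)ccc(C=O)c1CC=C(C)C | intermediate
12 | 3,4-bis(methoxymethoxy)-2-(3-methylbut-2-en-1-yl)benzaldehyde | COCOc1ccc(C=O)c(CC=C(C)C)c1OCOC | intermediate
13 | 4-methylresorcinol (4-methylbenzene-1,3-diol) | Cc1ccc(O)cc1O | starting material
14 | 1-(2,4-dihydroxy-5-methylphenyl)ethan-1-one | CC(=O)c1cc(C)c(O)cc1O | intermediate
15 | 1-[2-hydroxy-4-(methoxymethoxy)-5-methylphenyl]ethan-1-one | COCOc1cc(O)c(C(C)=O)cc1C | intermediate
16 | 3-[3,4-bis(methoxymethoxy)-2-(3-methylbut-2-en-1-yl)phenyl]-3-hydroxy-1-[2-hydroxy-4-(methoxymethoxy)-5-methylphenyl]propan-1-one (racemic, not isolated) | COCOc1cc(O)c(C(=O)CC(O)c2ccc(OCOC)c(OCOC)c2CC=C(C)C)cc1C | intermediate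
17 | (2E)-3-[3,4-bis(methoxymethoxy)-2-(3-methylbut-2-en-1-yl)phenyl]-1-[2-hydroxy-4-(methoxymethoxy)-5-methylphenyl]prop-2-en-1-one | COCOc1cc(O)c(C(=O)/C=C/c2ccc(OCOC)c(OCOC)c2CC=C(C)C)cc1C | intermediate
18 | (2R*,3R*)-2-[3,4-bis(methoxymethoxy)-2-(3-methylbut-2-en-1-yl)phenyl]-3-hydroxy-7-(methoxymethoxy)-6-methyl-2,3-dihydro-4H-chromen-4-one (racemic trans, one enantiomer drawn, not isolated) | CC(C)=CCc1c(OCOC)c(OCOC)ccc1[C@@H]1[C@@H](O)C(=O)c2cc(C)c(OCOC)cc2O1 | intermediate
19 | 2-[3,4-bis(methoxymethoxy)-2-(3-methylbut-2-en-1-yl)phenyl]-3-hydroxy-7-(methoxymethoxy)-6-methyl-4H-chromen-4-one | COCOc1cc2oc(-c3ccc(OCOC)c(OCOC)c3CC=C(C)C)c(O)c(=O)c2cc1C | intermediate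
20 | 2-[3,4-dihydroxy-2-(3-methylbut-2-en-1-yl)phenyl]-3,7-dihydroxy-6-methyl-4H-chromen-4-one (CNP0154747.0) | CC(C)=CCc1c(-c2oc3cc(O)c(C)cc3c(=O)c2O)ccc(O)c1O | target

**Step count**

Total: 13 steps. Longest linear sequence: 10 steps (1 → 3 → 4 → 5 → 6 → 7 → 8 → 11 → 12 → 13); steps 2 and 9–10 are side branches.

**Steps most likely to fail, with fallbacks**

Step 3. The β-alkyl ynoate is a sluggish dienophile, so cycloaddition may be slower than thermal decomposition of the electron-rich furan, or conjugate addition through furan C2 may compete with ring formation. The fallback sets out from 2 and 3 and returns at 7. It keeps the furan–alkynoate ring construction but uses the far more reactive unsubstituted propiolate 3 (toluene, 60 °C; then PPTS). This should give, through methyl 5-methoxy-7-oxabicyclo[2.2.1]hepta-2,5-diene-2-carboxylate F1, the phenol methyl 3-hydroxy-4-methoxybenzoate F2. The phenol is alkylated with 3-chloro-3-methylbut-1-yne (K2CO3, KI, CuI cat., acetone, 55 °C) to methyl 4-methoxy-3-[(2-methylbut-3-yn-2-yl)oxy]benzoate F3. Semi-hydrogenation (H2, Lindlar catalyst, quinoline, EtOAc) gives methyl 4-methoxy-3-[(2-methylbut-3-en-2-yl)oxy]benzoate F4. Heating (N,N-diethylaniline, 130 °C) triggers aromatic Claisen rearrangement to the only free ortho position, C2, through methyl 4-methoxy-2-(3-methylbut-2-en-1-yl)-3-oxocyclohexa-1,4-diene-1-carboxylate F5, which tautomerises to 7.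

Step 2. The doubly activated CH2 of the skipped enynoate may isomerise under base to the allenoate or conjugated dienoate, and SN2' attack could give the reverse-prenyl isomer. The fallback sets out from 4 and returns at 5. Prenyl bromide is alkylated without copper by lithium acetylide–ethylenediamine complex (DMSO, 15 °C) to 5-methylhex-4-en-1-yne F6. This terminal alkyne is deprotonated (n-BuLi, THF, −78 °C) and acylated with methyl chloroformate, so the ester is introduced last and the product never meets carbonate base.

Step 7. The thiolate may add to the formyl group or attack the acetal carbon of the MOM ether, or conversion may stall. The fallback sets out from 7 and returns at 12; it avoids a MOM group and a strong base during demethylation. Ester 7 is reduced (LiAlH4, THF, 0 °C) to 3-(hydroxymethyl)-6-methoxy-2-(3-methylbut-2-en-1-yl)phenol F7. The benzylic alcohol is oxidised (MnO2, CH2Cl2) to 3-hydroxy-4-methoxy-2-(3-methylbut-2-en-1-yl)benzaldehyde F8. The para-formyl methyl ether is cleaved with a non-basic halide nucleophile (LiCl, DMF, 150 °C), under which the 3-OH stays un-ionised, to give 3,4-dihydroxy-2-(3-methylbut-2-en-1-yl)benzaldehyde F9. Both phenols are then protected together (MOMCl 2.5 equiv, K2CO3, acetone) to give 12.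

**Further compounds**

F1 | step 3 | methyl 5-methoxy-7-oxabicyclo[2.2.1]hepta-2,5-diene-2-carboxylate (racemic) | COC(=O)C1=CC2OC1C=C2OC
F2 | step 3 | methyl 3-hydroxy-4-methoxybenzoate | COC(=O)c1ccc(OC)c(O)c1
F3 | step 3 | methyl 4-methoxy-3-[(2-methylbut-3-yn-2-yl)oxy]benzoate | COC(=O)c1ccc(OC)c(OC(C)(C)C#C)c1
F4 | step 3 | methyl 4-methoxy-3-[(2-methylbut-3-en-2-yl)oxy]benzoate | COC(=O)c1ccc(OC)c(OC(C)(C)C=C)c1
F5 | step 3 | methyl 4-methoxy-2-(3-methylbut-2-en-1-yl)-3-oxocyclohexa-1,4-diene-1-carboxylate (racemic) | COC(=O)C1=CC=C(OC)C(=O)C1CC=C(C)C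
F6 | step 2 | 5-methylhex-4-en-1-yne | C#CCC=C(C)C
F7 | step 7 | 3-(hydroxymethyl)-6-methoxy-2-(3-methylbut-2-en-1-yl)phenol | COc1ccc(CO)c(CC=C(C)C)c1O
F8 | step 7 | 3-hydroxy-4-methoxy-2-(3-methylbut-2-en-1-yl)benzaldehyde | COc1ccc(C=O)c(CC=C(C)C)c1O
F9 | step 7 | 3,4-dihydroxy-2-(3-methylbut-2-en-1-yl)benzaldehyde | O=Cc1ccc(O)c(O)c1CC=C(C)C
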